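**Retrosynthetic overview**

1. Target 28 ⇐ bis(tert-butyl ester) 27 (acidolysis) ⇐ B-alkyl Suzuki coupling at C12–C13 between the 9-BBN adduct of vinyl decalin 19 and the (Z)-β-iodo enoate 25.
2. 19 ⇐ 6-keto-9-formyl decalin 15: C11=C12 by Wittig methylenation, C6=C7 by enol triflate reduction.
3. Ring B (the only ring closed in the route) ⇐ keto enal 13 by intramolecular Michael addition of C7 to C8, which equilibrates C8 and C9 to equatorial.
4. 13 ⇐ cyclohexanone 8: the C1 oxygen leaves through the enol triflate, the vinyl group becomes the methyl ketone, the acetal becomes the aldehyde. Ring A is never closed; it is the ring of enone 4.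
5. 8 ⇐ 4 + 5 + 3 in one flask. The strategy rests on C5 and C10 of ring A being the β- and α-carbons of 2,4,4-trimethylcyclohexenone, so that C5–C6 and C10–C9 of ring B can be attached trans across the future ring fusion.

Key step: step 2

Remark: atom numbers are labdane numbers (C1–C10 decalin, C11–C16 side chain, C17 the carboxyl carbon on C8, C20 the methyl on C10).
Assumption: the sense of induction of the ferrocenyl diphosphine in step 2 is not known for enone 4; both ligand enantiomers are commercial, and the one that gives (3R)-6 is chosen from the sense the first run shows at C5.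
Assumption: 8 is drawn as the 2E isomer expected from protonation of allenolate 7 on the side of the smaller acetal group; the 2Z isomer would follow the same route, because the C8=C9 geometry disappears in step 7.
Assumption: enone 4 and the THP ether of propargyl alcohol (20) are bought.

**Route**

Step 1
Reactants: 1 3,3-diethoxyprop-1-yne
Product: 3 tert-butyl 4,4-diethoxybut-2-ynoate, via lithium acetylide 2 (not isolated)
Conditions: n-BuLi, THF, −78 °C; then Boc2O, −78 → 0 °C
Reagents that add atoms: di-tert-butyl dicarbonate, CC(C)(C)OC(=O)OC(=O)OC(C)(C)C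
Why: Deprotonation of the terminal alkyne and C-acylation of the lithium acetylide with Boc2O is the standard route to tert-butyl alkynoates, and the diethyl acetal is inert to base.

Step 2
Reactants: 4 2,4,4-trimethylcyclohex-2-en-1-one; 5 vinylmagnesium bromide; 3 tert-butyl 4,4-diethoxybut-2-ynoate
Product: 8 tert-butyl (2E)-4,4-diethoxy-3-[(1R,6R)-6-ethenyl-1,5,5-trimethyl-2-oxocyclohexyl]but-2-enoate, via bromomagnesium enolate 6 (not isolated), via bromomagnesium allenolate 7 (not isolated)
Conditions: CuBr·SMe2 (5 mol%), 1-[2-(diphenylphosphino)ferrocenyl]ethyldicyclohexylphosphine (Josiphos, C36H44FeP2, 6 mol%, enantiomer as required for (3R)-6), t-BuOMe, −78 °C, slow addition of 5 (THF solution); then 3, DMPU, −78 → −40 °C; aq NH4Cl at −78 °C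
Reagents that add atoms: none
Why: Proposed new method: monovalent copper bound to the chiral diphosphine transfers the vinyl group of 5 to C5, the β-carbon of 4 (copper π-complex, oxidative addition, reductive elimination), and the bromomagnesium enolate 6 released adds through C10 to the ynoate carbon β to the ester (C9, which carries the acetal), the allenolate 7 being protonated on work-up. The closest known reaction type is the copper-catalysed asymmetric conjugate addition of Grignard reagents to cyclohexenones with one-flask trapping of the magnesium enolate by a carbon electrophile; vinyl transfer to a 2,4,4-trisubstituted enone and trapping by an alkynoate have not been shown. No ring is closed: the two skeletal bonds C5–C6 and C10–C9 are formed on the existing ring A. C5 is set by the chiral ligand on copper, and C10 is set by the substrate, since the ynoate should approach the enolate face anti to the adjacent C5 vinyl group, which gives the trans relationship of the later ring fusion. The step needs 1,4- over 1,2-addition of the Grignard reagent (slow addition at −78 °C to the copper catalyst in a weakly coordinating ether), C- over O-attack at C9 and not C8 of the ynoate (polarisation by the ester and the unhindered linear alkyne), and a cold quench so that 7 is protonated before it can add to the C1 carbonyl.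

Step 3
Reactants: 8 tert-butyl (2E)-4,4-diethoxy-3-[(1R,6R)-6-ethenyl-1,5,5-trimethyl-2-oxocyclohexyl]but-2-enoate
Product: 10 tert-butyl (2E)-4,4-diethoxy-3-[(1R,6R)-6-ethenyl-1,5,5-trimethyl-2-(trifluoromethanesulfonyloxy)cyclohex-2-en-1-yl]but-2-enoate, via potassium enolate 9 (not isolated)
Conditions: KHMDS, THF, −78 °C; then PhNTf2, −78 → 0 °C
Reagents that add atoms: N-phenylbis(trifluoromethanesulfonimide), O=S(=O)(N(c1ccccc1)S(=O)(=O)C(F)(F)F)C(F)(F)F
Why: Kinetic enolate O-triflation, in which only C2 carries α-hydrogens (C10 is quaternary), so a single enol triflate can form, and the enoate, acetal and vinyl group are inert to KHMDS at −78 °C.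

Step 4
Reactants: 10 the C1 enol triflate
Product: 11 tert-butyl (2E)-4,4-diethoxy-3-[(1R,6R)-6-ethenyl-1,5,5-trimethylcyclohex-2-en-1-yl]but-2-enoate
Conditions: Pd(OAc)2 (5 mol%), PPh3 (10 mol%), HCO2H, Et3N, DMF, 60 °C
Reagents that add atoms: none
Why: Palladium-catalysed formate reduction of an enol triflate (oxidative addition to zerovalent palladium, formate exchange, decarboxylation, reductive elimination) replaces C1–O by C1–H without a radical or anion at C1, which would invite a 1,2-shift of the neighbouring alkenyl group, and the buffered medium spares acetal and tert-butyl ester.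

Step 5
Reactants: 11 the vinyl cyclohexene acetal
Product: 12 tert-butyl (2E)-3-[(1R,6R)-6-acetyl-1,5,5-trimethylcyclohex-2-en-1-yl]-4,4-diethoxybut-2-enoate
Conditions: PdCl2 (10 mol%), CuCl, O2 (1 atm), DMF–H2O 7:1, rt
Reagents that add atoms: water, O
Why: Tsuji–Wacker oxidation, in which Markovnikov hydroxypalladation of the monosubstituted vinyl group gives the methyl ketone C6(=O)–C7H3, while the 1,2-disubstituted ring alkene and the electron-poor trisubstituted enoate are much less reactive towards divalent palladium.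

Step 6
Reactants: 12 the methyl ketone acetal
Product: 13 tert-butyl (2E)-3-[(1R,6R)-6-acetyl-1,5,5-trimethylcyclohex-2-en-1-yl]-4-oxobut-2-enoate
Conditions: TsOH·H2O (0.2 equiv), acetone–H2O 10:1, rt
Reagents that add atoms: water, O
Why: Acid-catalysed acetal hydrolysis under conditions too mild to cleave the tert-butyl ester turns C11 into the aldehyde that activates C8 as a Michael acceptor.

Step 7
Reactants: 13 the keto enal
Product: 14 tert-butyl (1R,2S,4aR,8aS)-1-formyl-5,5,8a-trimethyl-4-oxo-1,2,3,4,4a,5,6,8a-octahydronaphthalene-2-carboxylate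
Conditions: t-BuOK (0.3 equiv), t-BuOH–THF 1:4, 0 °C → rt; AcOH quench
Reagents that add atoms: none
Why: Intramolecular Michael addition (6-endo-trig) of the methyl-ketone enolate C7 to C8, the β-carbon of the enal, closes ring B; the competing 1,2-addition to the aldehyde is reversible under catalytic alkoxide whereas the conjugate adduct is the thermodynamic sink, and retro-Michael and enolisation equilibria should place the C8 ester and the C9 formyl group equatorial (trans to each other, C9–CHO cis to C20) on a trans-fused decalin.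

Step 8
Reactants: 14 the bicyclic keto aldehyde with C1=C2
Product: 15 tert-butyl (1R,2S,4aR,8aS)-1-formyl-5,5,8a-trimethyl-4-oxodecahydronaphthalene-2-carboxylate
Conditions: H2 (1 atm), 10% Pd/C, EtOAc, rt
Reagents that add atoms: none
Why: Catalytic hydrogenation of the only remaining C=C (C1=C2) completes the removal of the C1 oxygen, ketone, aldehyde and ester are not reduced at 1 atm over Pd/C, and no stereocentre is created.

Step 9
Reactants: 15 the saturated keto aldehyde
Product: 16 tert-butyl (1R,2S,4aR,8aS)-1-ethenyl-5,5,8a-trimethyl-4-oxodecahydronaphthalene-2-carboxylate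
Conditions: Ph3PCH3Br, KHMDS, THF, 0 °C; then 15, −78 → 0 °C
Reagents that add atoms: methyltriphenylphosphonium bromide, C[P+](c1ccccc1)(c1ccccc1)c1ccccc1.[Br-]
Why: Wittig methylenation, in which the aldehyde reacts far faster than the hindered C6 ketone with one equivalent of ylide at low temperature, and C9, if it enolises, returns to the equatorial configuration.

Step 10
Reactants: 16 the C9-vinyl 6-ketone
Product: 18 tert-butyl (1R,2R,4aR,8aS)-1-ethenyl-5,5,8a-trimethyl-4-(trifluoromethanesulfonyloxy)-1,2,4a,5,6,7,8,8a-octahydronaphthalene-2-carboxylate, via potassium enolate 17 (not isolated)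
Conditions: KHMDS (1.05 equiv), THF, −78 °C; then PhNTf2, −78 → −20 °C
Reagents that add atoms: N-phenylbis(trifluoromethanesulfonimide), O=S(=O)(N(c1ccccc1)S(=O)(=O)C(F)(F)F)C(F)(F)F
Why: Kinetic deprotonation should occur at the C7 methylene and not at the hindered tertiary C5–H or the less acidic C8–H, and O-triflation of that enolate fixes the C6=C7 double bond.

Step 11
Reactants: 18 the C6 enol triflate
Product: 19 tert-butyl (1R,2S,4aR,8aS)-1-ethenyl-5,5,8a-trimethyl-1,2,4a,5,6,7,8,8a-octahydronaphthalene-2-carboxylate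
Conditions: Pd(OAc)2 (5 mol%), PPh3 (10 mol%), HCO2H, Et3N, DMF, 60 °C
Reagents that add atoms: none
Why: The same palladium-catalysed formate reduction of an enol triflate as in step 4, whose mild amine/formate medium should neither move the C6=C7 double bond into conjugation with the C8 ester nor epimerise C8.

Step 12
Reactants: 20 2-(prop-2-yn-1-yloxy)oxane
Product: 22 tert-butyl 4-(oxan-2-yloxy)but-2-ynoate, via lithium acetylide 21 (not isolated)
Conditions: n-BuLi, THF, −78 °C; then Boc2O, −78 → 0 °C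
Reagents that add atoms: di-tert-butyl dicarbonate, CC(C)(C)OC(=O)OC(=O)OC(C)(C)C
Why: Acetylide C-acylation with Boc2O as in step 1, which the THP acetal tolerates.

Step 13
Reactants: 22 tert-butyl 4-(oxan-2-yloxy)but-2-ynoate
Product: 23 tert-butyl 4-hydroxybut-2-ynoate
Conditions: PPTS (0.1 equiv), EtOH, 50 °C
Reagents that add atoms: none
Why: Acid-catalysed transacetalisation to ethanol removes the THP group without touching the tert-butyl ester or the ynoate.

Step 14
Reactants: 23 tert-butyl 4-hydroxybut-2-ynoate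
Product: 24 tert-butyl 4-acetoxybut-2-ynoate
Conditions: Ac2O, pyridine, DMAP (cat.), CH2Cl2, 0 °C → rt
Reagents that add atoms: acetic anhydride, CC(=O)OC(C)=O
Why: Standard DMAP-catalysed acetylation of a primary alcohol.

Step 15
Reactants: 24 tert-butyl 4-acetoxybut-2-ynoate
Product: 25 tert-butyl (2Z)-4-acetoxy-3-iodobut-2-enoate
Conditions: NaI, AcOH, 70 °C
Reagents that add atoms: sodium iodide, [Na+].[I-]
Why: Conjugate hydroiodination of an ynoate, in which iodide adds to the β-carbon and the allenolate is protonated anti, gives the (Z)-β-iodo enoate with iodine cis to the ester, the geometry needed for C12 cis to C15.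

Step 16
Reactants: 19 the vinyl decalin ester; 25 tert-butyl (2Z)-4-acetoxy-3-iodobut-2-enoate
Product: 27 tert-butyl (1R,2S,4aR,8aS)-1-[(3E)-3-(acetoxymethyl)-5-tert-butoxy-5-oxopent-3-en-1-yl]-5,5,8a-trimethyl-1,2,4a,5,6,7,8,8a-octahydronaphthalene-2-carboxylate, via B-alkyl-9-BBN adduct 26 (not isolated)
Conditions: 9-BBN dimer, THF, 0 °C → rt; then 25, PdCl2(dppf) (dppf = 1,1'-bis(diphenylphosphino)ferrocene, 5 mol%), AsPh3, 3 M aq K3PO4, DMF, rt
Reagents that add atoms: none
Why: 9-BBN hydroborates only the monosubstituted C11=C12 vinyl group (boron on C12), and the B-alkyl Suzuki–Miyaura coupling with the β-iodo enoate proceeds with retention of alkene geometry to give the 13E side chain under a base mild enough for the acetate and the β,γ-unsaturated ester.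

Step 17
Reactants: 27 the bis(tert-butyl ester)
Product: 28 (1R,2S,4aR,8aS)-1-[(3E)-3-(acetoxymethyl)-4-carboxybut-3-en-1-yl]-5,5,8a-trimethyl-1,2,4a,5,6,7,8,8a-octahydronaphthalene-2-carboxylic acid (CNP0108723.1)
Conditions: TFA–CH2Cl2 1:3, 0 °C → rt
Reagents that add atoms: none
Why: Acidolysis of both tert-butyl esters through the tert-butyl cation should leave the primary acetate, both alkenes and all four stereocentres untouched.

**Compound list**

1 | 3,3-diethoxyprop-1-yne | C#CC(OCC)OCC | starting material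
2 | lithium 3,3-diethoxyprop-1-yn-1-ide (not isolated) | [Li]C#CC(OCC)OCC | intermediate
3 | tert-butyl 4,4-diethoxybut-2-ynoate | CCOC(OCC)C#CC(=O)OC(C)(C)C | intermediate
4 | 2,4,4-trimethylcyclohex-2-en-1-one | CC1=CC(C)(C)CCC1=O | starting material
5 | vinylmagnesium bromide | C=C[Mg]Br | starting material
6 | bromomagnesium (3R)-3-ethenyl-2,4,4-trimethylcyclohex-1-en-1-olate (not isolated) | C=C[C@@H]1C(C)(C)CCC(O[Mg]Br)=C1C | intermediate
7 | bromomagnesium 1-tert-butoxy-4,4-diethoxy-3-[(1R,6R)-6-ethenyl-1,5,5-trimethyl-2-oxocyclohexyl]buta-1,2-dien-1-olate (not isolated) | C=C[C@@H]1C(C)(C)CCC(=O)[C@@]1(C)C(C(OCC)OCC)=C=C(O[Mg]Br)OC(C)(C)C | intermediate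
8 | tert-butyl (2E)-4,4-diethoxy-3-[(1R,6R)-6-ethenyl-1,5,5-trimethyl-2-oxocyclohexyl]but-2-enoate (vinyl and alkenyl trans) | C=C[C@@H]1C(C)(C)CCC(=O)[C@@]1(C)/C(C(OCC)OCC)=C\C(=O)OC(C)(C)C | intermediate
9 | potassium enolate of 8, C1–OK with C1=C2 (not isolated) | C=C[C@@H]1C(C)(C)CC=C(O[K])[C@@]1(C)/C(C(OCC)OCC)=C\C(=O)OC(C)(C)C | intermediate
10 | tert-butyl (2E)-4,4-diethoxy-3-[(1R,6R)-6-ethenyl-1,5,5-trimethyl-2-(trifluoromethanesulfonyloxy)cyclohex-2-en-1-yl]but-2-enoate | C=C[C@@H]1C(C)(C)CC=C(OS(=O)(=O)C(F)(F)F)[C@@]1(C)/C(C(OCC)OCC)=C\C(=O)OC(C)(C)C | intermediate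
11 | tert-butyl (2E)-4,4-diethoxy-3-[(1R,6R)-6-ethenyl-1,5,5-trimethylcyclohex-2-en-1-yl]but-2-enoate | C=C[C@@H]1C(C)(C)CC=C[C@@]1(C)/C(C(OCC)OCC)=C\C(=O)OC(C)(C)C | intermediate
12 | tert-butyl (2E)-3-[(1R,6R)-6-acetyl-1,5,5-trimethylcyclohex-2-en-1-yl]-4,4-diethoxybut-2-enoate | CC(=O)[C@@H]1C(C)(C)CC=C[C@@]1(C)/C(C(OCC)OCC)=C\C(=O)OC(C)(C)C | intermediate
13 | tert-butyl (2E)-3-[(1R,6R)-6-acetyl-1,5,5-trimethylcyclohex-2-en-1-yl]-4-oxobut-2-enoate | CC(=O)[C@@H]1C(C)(C)CC=C[C@@]1(C)/C(C=O)=C\C(=O)OC(C)(C)C | intermediate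
14 | tert-butyl (1R,2S,4aR,8aS)-1-formyl-5,5,8a-trimethyl-4-oxo-1,2,3,4,4a,5,6,8a-octahydronaphthalene-2-carboxylate (trans-fused; ester and formyl equatorial) | O=C[C@@H]1[C@@H](C(=O)OC(C)(C)C)CC(=O)[C@@H]2C(C)(C)CC=C[C@@]12C | intermediate
15 | tert-butyl (1R,2S,4aR,8aS)-1-formyl-5,5,8a-trimethyl-4-oxodecahydronaphthalene-2-carboxylate | O=C[C@@H]1[C@@H](C(=O)OC(C)(C)C)CC(=O)[C@@H]2C(C)(C)CCC[C@@]12C | intermediate
16 | tert-butyl (1R,2S,4aR,8aS)-1-ethenyl-5,5,8a-trimethyl-4-oxodecahydronaphthalene-2-carboxylate | C=C[C@@H]1[C@@H](C(=O)OC(C)(C)C)CC(=O)[C@@H]2C(C)(C)CCC[C@@]12C | intermediate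
17 | potassium enolate of 16, C6–OK with C6=C7 (not isolated) | C=C[C@@H]1[C@@H](C(=O)OC(C)(C)C)C=C(O[K])[C@@H]2C(C)(C)CCC[C@@]12C | intermediate
18 | tert-butyl (1R,2R,4aR,8aS)-1-ethenyl-5,5,8a-trimethyl-4-(trifluoromethanesulfonyloxy)-1,2,4a,5,6,7,8,8a-octahydronaphthalene-2-carboxylate | C=C[C@@H]1[C@@H](C(=O)OC(C)(C)C)C=C(OS(=O)(=O)C(F)(F)F)[C@@H]2C(C)(C)CCC[C@@]12C | intermediate
19 | tert-butyl (1R,2S,4aR,8aS)-1-ethenyl-5,5,8a-trimethyl-1,2,4a,5,6,7,8,8a-octahydronaphthalene-2-carboxylate | C=C[C@@H]1[C@@H](C(=O)OC(C)(C)C)C=C[C@@H]2C(C)(C)CCC[C@@]12C | intermediate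
20 | 2-(prop-2-yn-1-yloxy)oxane (THP ether of propargyl alcohol, racemic) | C#CCOC1CCCCO1 | starting material
21 | lithium 3-(oxan-2-yloxy)prop-1-yn-1-ide (not isolated) | [Li]C#CCOC1CCCCO1 | intermediate
22 | tert-butyl 4-(oxan-2-yloxy)but-2-ynoate | CC(C)(C)OC(=O)C#CCOC1CCCCO1 | intermediate
23 | tert-butyl 4-hydroxybut-2-ynoate | CC(C)(C)OC(=O)C#CCO | intermediate
24 | tert-butyl 4-acetoxybut-2-ynoate | CC(=O)OCC#CC(=O)OC(C)(C)C | intermediate
25 | tert-butyl (2Z)-4-acetoxy-3-iodobut-2-enoate | CC(=O)OC/C(I)=C/C(=O)OC(C)(C)C | intermediate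
26 | tert-butyl (1R,2S,4aR,8aS)-1-[2-(9-borabicyclo[3.3.1]nonan-9-yl)ethyl]-5,5,8a-trimethyl-1,2,4a,5,6,7,8,8a-octahydronaphthalene-2-carboxylate (not isolated) | C1CCC2CCCC1B2CC[C@@H]1[C@@H](C(=O)OC(C)(C)C)C=C[C@@H]2C(C)(C)CCC[C@@]12C | intermediate
27 | tert-butyl (1R,2S,4aR,8aS)-1-[(3E)-3-(acetoxymethyl)-5-tert-butoxy-5-oxopent-3-en-1-yl]-5,5,8a-trimethyl-1,2,4a,5,6,7,8,8a-octahydronaphthalene-2-carboxylate | CC(=O)OC/C(=C/C(=O)OC(C)(C)C)CC[C@@H]1[C@@H](C(=O)OC(C)(C)C)C=C[C@@H]2C(C)(C)CCC[C@@]12C | intermediate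
28 | (1R,2S,4aR,8aS)-1-[(3E)-3-(acetoxymethyl)-4-carboxybut-3-en-1-yl]-5,5,8a-trimethyl-1,2,4a,5,6,7,8,8a-octahydronaphthalene-2-carboxylic acid (CNP0108723.1) | CC(=O)OC/C(=C/C(=O)O)CC[C@@H]1[C@@H](C(=O)O)C=C[C@@H]2C(C)(C)CCC[C@@]12C | target

**Step count**

Total: 17 steps. Longest linear sequence: 13 steps (steps 1–11, 16 and 17); steps 12–15 build the side-chain fragment 25.

**Steps most likely to fail**

Step 2 (key step). Vinyl transfer to the hindered, α-substituted enone may be slow, may give way to 1,2-addition, or may proceed with low enantioselectivity. The congested magnesium enolate may then fail to add through C10 to the ynoate (O-addition, proton transfer, closure of the allenolate onto the C1 carbonyl) or may add with poor facial selectivity. The fallback sets out from 4 and 5 and comes back at 8. It separates the two bond formations, each by known chemistry. The copper/diphosphine-catalysed vinyl addition is run in the presence of Me3SiCl, which accelerates conjugate addition and traps the enolate, and the silyl enol ether {[(3R)-3-ethenyl-2,4,4-trimethylcyclohex-1-en-1-yl]oxy}trimethylsilane F1 is isolated and its enantiomeric purity checked. MeLi in THF at 0 °C then cleaves the Si–O bond to give the regiodefined lithium (3R)-3-ethenyl-2,4,4-trimethylcyclohex-1-en-1-olate F2. This more reactive enolate is added to ynoate 3 in THF–DMPU at −78 °C and quenched cold, giving 8.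

Step 7. The C7 enolate may add 1,2 to the aldehyde and the ketol may dehydrate, so that an aldol condensation forming a six-membered ring through C11 drains material before the conjugate addition to C8 can win. The fallback sets out from 13 and comes back at 19. It replaces the aldehyde by a nitrile, which activates C8 equally but is not attacked by a ketone enolate under these conditions.
- Hydroxylamine hydrochloride and pyridine in ethanol at 0 °C convert the aldehyde of 13 selectively into tert-butyl (2E)-3-[(1R,6R)-6-acetyl-1,5,5-trimethylcyclohex-2-en-1-yl]-4-(hydroxyimino)but-2-enoate F3.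
- Trifluoroacetic anhydride and pyridine dehydrate it to tert-butyl (2E)-3-[(1R,6R)-6-acetyl-1,5,5-trimethylcyclohex-2-en-1-yl]-3-cyanoprop-2-enoate F4.
- Catalytic t-BuOK in t-BuOH–THF closes ring B by Michael addition of C7 to C8 to give tert-butyl (1R,2S,4aR,8aS)-1-cyano-5,5,8a-trimethyl-4-oxo-1,2,3,4,4a,5,6,8a-octahydronaphthalene-2-carboxylate F5.
- Hydrogenation over Pd/C gives tert-butyl (1R,2S,4aR,8aS)-1-cyano-5,5,8a-trimethyl-4-oxodecahydronaphthalene-2-carboxylate F6.
- KHMDS and PhNTf2 give tert-butyl (1R,2R,4aR,8aS)-1-cyano-5,5,8a-trimethyl-4-(trifluoromethanesulfonyloxy)-1,2,4a,5,6,7,8,8a-octahydronaphthalene-2-carboxylate F7.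
- Pd(OAc)2/PPh3 with formic acid and Et3N gives tert-butyl (1R,2S,4aR,8aR)-1-cyano-5,5,8a-trimethyl-1,2,4a,5,6,7,8,8a-octahydronaphthalene-2-carboxylate F8.
- DIBAL-H in toluene at −78 °C followed by aqueous acid gives tert-butyl (1R,2S,4aR,8aR)-1-formyl-5,5,8a-trimethyl-1,2,4a,5,6,7,8,8a-octahydronaphthalene-2-carboxylate F9.
- Wittig methylenation of F9 with Ph3P=CH2 gives 19.

Step 5. The vinyl group sits on C5 between two quaternary carbons, so hydroxypalladation at C6 may be slow or may turn anti-Markovnikov, and the acidic copper/palladium medium may start to cleave the acetal. The fallback sets out from 11 and comes back at 12. It hydrates the alkene by a different mechanism and then oxidises. Hg(OAc)2 in THF–H2O adds Markovnikov to the terminal alkene, much faster than to the ring alkene or the enoate, to give the organomercurial tert-butyl (2E)-3-{(1R,6R)-6-[2-(acetoxymercurio)-1-hydroxyethyl]-1,5,5-trimethylcyclohex-2-en-1-yl}-4,4-diethoxybut-2-enoate F10. Alkaline NaBH4 demercurates it to the secondary alcohol tert-butyl (2E)-4,4-diethoxy-3-[(1R,6R)-6-(1-hydroxyethyl)-1,5,5-trimethylcyclohex-2-en-1-yl]but-2-enoate F11, a mixture of carbinol epimers. Dess–Martin periodinane in CH2Cl2 oxidises it to 12.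

**Further compounds**

F1 | step 2 | {[(3R)-3-ethenyl-2,4,4-trimethylcyclohex-1-en-1-yl]oxy}trimethylsilane | C=C[C@@H]1C(C)(C)CCC(O[Si](C)(C)C)=C1C
F2 | step 2 | lithium (3R)-3-ethenyl-2,4,4-trimethylcyclohex-1-en-1-olate | C=C[C@@H]1C(C)(C)CCC(O[Li])=C1C
F3 | step 7 | tert-butyl (2E)-3-[(1R,6R)-6-acetyl-1,5,5-trimethylcyclohex-2-en-1-yl]-4-(hydroxyimino)but-2-enoate | CC(=O)[C@@H]1C(C)(C)CC=C[C@@]1(C)/C(C=NO)=C\C(=O)OC(C)(C)C
F4 | step 7 | tert-butyl (2E)-3-[(1R,6R)-6-acetyl-1,5,5-trimethylcyclohex-2-en-1-yl]-3-cyanoprop-2-enoate | CC(=O)[C@@H]1C(C)(C)CC=C[C@@]1(C)/C(C#N)=C\C(=O)OC(C)(C)C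
F5 | step 7 | tert-butyl (1R,2S,4aR,8aS)-1-cyano-5,5,8a-trimethyl-4-oxo-1,2,3,4,4a,5,6,8a-octahydronaphthalene-2-carboxylate | N#C[C@@H]1[C@@H](C(=O)OC(C)(C)C)CC(=O)[C@@H]2C(C)(C)CC=C[C@@]12C
F6 | step 7 | tert-butyl (1R,2S,4aR,8aS)-1-cyano-5,5,8a-trimethyl-4-oxodecahydronaphthalene-2-carboxylate | N#C[C@@H]1[C@@H](C(=O)OC(C)(C)C)CC(=O)[C@@H]2C(C)(C)CCC[C@@]12C
F7 | step 7 | tert-butyl (1R,2R,4aR,8aS)-1-cyano-5,5,8a-trimethyl-4-(trifluoromethanesulfonyloxy)-1,2,4a,5,6,7,8,8a-octahydronaphthalene-2-carboxylate | N#C[C@@H]1[C@@H](C(=O)OC(C)(C)C)C=C(OS(=O)(=O)C(F)(F)F)[C@@H]2C(C)(C)CCC[C@@]12C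
F8 | step 7 | tert-butyl (1R,2S,4aR,8aR)-1-cyano-5,5,8a-trimethyl-1,2,4a,5,6,7,8,8a-octahydronaphthalene-2-carboxylate | N#C[C@@H]1[C@@H](C(=O)OC(C)(C)C)C=C[C@@H]2C(C)(C)CCC[C@@]12C
F9 | step 7 | tert-butyl (1R,2S,4aR,8aR)-1-formyl-5,5,8a-trimethyl-1,2,4a,5,6,7,8,8a-octahydronaphthalene-2-carboxylate | O=C[C@@H]1[C@@H](C(=O)OC(C)(C)C)C=C[C@@H]2C(C)(C)CCC[C@@]12C
F10 | step 5 | tert-butyl (2E)-3-{(1R,6R)-6-[2-(acetoxymercurio)-1-hydroxyethyl]-1,5,5-trimethylcyclohex-2-en-1-yl}-4,4-diethoxybut-2-enoate | CC(=O)O[Hg]CC(O)[C@@H]1C(C)(C)CC=C[C@@]1(C)/C(C(OCC)OCC)=C\C(=O)OC(C)(C)C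
F11 | step 5 | tert-butyl (2E)-4,4-diethoxy-3-[(1R,6R)-6-(1-hydroxyethyl)-1,5,5-trimethylcyclohex-2-en-1-yl]but-2-enoate | CC(O)[C@@H]1C(C)(C)CC=C[C@@]1(C)/C(C(OCC)OCC)=C\C(=O)OC(C)(C)C
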